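## Retrosynthetic overview

1. The senecioyl ester C–O bond and the two silyl ethers are cut last (fluoride deprotection, then Steglich esterification).
2. The quinone ring (C1, C2, C3, C4, C4a, C8a) is cut at C2=C3. It is closed by oxidative coupling of the two enol termini of an arene-1,2-diyl bis(trimethylsilyl enol ether), and the same oxidant carries the resulting 1,4-diketone on to the quinone.
3. Enabling feature: C2 and C3 are unsubstituted CH atoms, each α to a carbonyl (C1, C4) carried by the adjacent arene carbons C8a and C4a. The quinone ring is therefore the tail-to-tail dimer of two ortho acetyl groups, and its 1,4-diketone precursor is the keto tautomer of a hydroquinone.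
4. The benzenoid ring (C4a, C5 to C8, C8a) comes from a Diels–Alder/ring-opening benzannulation of a 3-substituted 2-methoxyfuran with hex-3-yne-2,5-dione. This one step places OMe next to the side chain, OH para to it, and both acetyl groups.
5. The stereocentre is set on the furan by CBS reduction. Ring order: benzenoid ring first (step 8), quinone ring second (step 11).

Key step: step 11

Assumption: methyl 4,5-dibromofuran-2-carboxylate, 4-methylpent-3-enoic acid, N,O-dimethylhydroxylamine hydrochloride, hex-3-yne-2,5-diol and 3-methylbut-2-enoic acid are taken as purchasable; the carbinol carbon of the target is (R).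

Abbreviations: TBS = tert-butyldimethylsilyl, TMS = trimethylsilyl, CDI = 1,1'-carbonyldiimidazole.

## Route

Step 1
Reactants: 1 methyl 4,5-dibromofuran-2-carboxylate
Product: 3 4-bromo-5-methoxyfuran-2-carboxylic acid, via methyl ester 2 (not isolated)
Conditions: NaOMe (3 equiv), MeOH, reflux; then aq. NaOH, 60 °C; then HCl to pH 2, 0 °C
Reagents that add atoms: sodium methoxide C[O-].[Na+]; sodium hydroxide [OH-].[Na+]
Why: Addition–elimination (SNAr) of methoxide at C5, whose bromide is vinylogously activated by the 2-ester while the C4 bromide is not, followed by ester saponification in the same flask, the classical entry to 5-alkoxy-2-furoic acids.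

Step 2
Reactants: 3 4-bromo-5-methoxyfuran-2-carboxylic acid
Product: 4 3-bromo-2-methoxyfuran
Conditions: Cu powder (catalytic), quinoline, 190 °C, product distilled off and kept over K2CO3
Reagents that add atoms: none
Why: Copper-assisted thermal protodecarboxylation, the classical way from 5-alkoxy-2-furoic acids to 2-alkoxyfurans, should leave the 3-bromide untouched and give a distillable furan.

Step 3
Reactants: 5 4-methylpent-3-enoic acid; 6 N,O-dimethylhydroxylamine hydrochloride
Product: 7 N-methoxy-N,4-dimethylpent-3-enamide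
Conditions: CDI, CH2Cl2, 0 °C to rt; then 6, rt
Reagents that add atoms: none
Why: Weinreb amide formation through the acyl imidazolide proceeds without strong base, so the β,γ-double bond should not move into conjugation.

Step 4
Reactants: 4 3-bromo-2-methoxyfuran; 7 N-methoxy-N,4-dimethylpent-3-enamide
Product: 9 1-(2-methoxyfuran-3-yl)-4-methylpent-3-en-1-one, via 3-lithio-2-methoxyfuran 8 (not isolated)
Conditions: n-BuLi, THF, −78 °C; then 7, −78 to −40 °C; aq. NH4Cl
Reagents that add atoms: none
Why: Bromine–lithium exchange at −78 °C gives the 3-lithiofuran, held by the neighbouring methoxy group, and its acylation stops at the ketone because the chelated tetrahedral adduct only collapses on work-up (Weinreb ketone synthesis).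

Step 5
Reactants: 9 1-(2-methoxyfuran-3-yl)-4-methylpent-3-en-1-one
Product: 10 (1R)-1-(2-methoxyfuran-3-yl)-4-methylpent-3-en-1-ol
Conditions: (S)-2-methyl-CBS-oxazaborolidine (15 mol %), catecholborane, toluene, −78 °C; aq. NaOH work-up
Reagents that add atoms: none
Why: Corey–Bakshi–Shibata reduction: the (S)-oxazaborolidine binds the ketone with the furyl group as the large and the prenyl-bearing CH2 as the small substituent and delivers hydride to the face that gives the (R)-carbinol, as for aryl n-alkyl ketones, while catecholborane at −78 °C leaves the alkene alone.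

Step 6
Reactants: 10 (1R)-1-(2-methoxyfuran-3-yl)-4-methylpent-3-en-1-ol
Product: 11 tert-butyl{[(1R)-1-(2-methoxyfuran-3-yl)-4-methylpent-3-en-1-yl]oxy}dimethylsilane
Conditions: TBSCl, imidazole, DMF, rt
Reagents that add atoms: tert-butyldimethylsilyl chloride CC(C)(C)[Si](C)(C)Cl
Why: Silylation under basic conditions caps the carbinol, which as a free alcohol next to the electron-rich furan would ionise easily, and does not touch the stereocentre.

Step 7
Reactants: 12 hex-3-yne-2,5-diol (mixture of stereoisomers)
Product: 13 hex-3-yne-2,5-dione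
Conditions: CrO3, H2SO4, acetone, 0 °C
Reagents that add atoms: none
Why: Jones oxidation of the bis-propargylic diol is the established preparation of this ynedione, which is used at once because it polymerises on storage.

Step 8
Reactants: 11 tert-butyl{[(1R)-1-(2-methoxyfuran-3-yl)-4-methylpent-3-en-1-yl]oxy}dimethylsilane; 13 hex-3-yne-2,5-dione
Product: 15 1,1'-{3-hydroxy-6-methoxy-5-[(1R)-1-(TBSO)-4-methylpent-3-en-1-yl]-1,2-phenylene}di(ethan-1-one), via oxanorbornadiene adduct 14 (not isolated)
Conditions: CH2Cl2, 0 °C to rt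
Reagents that add atoms: none
Why: Diels–Alder reaction of the electron-rich 2-methoxyfuran with the doubly activated alkyne is followed by spontaneous opening of the bridging ketal C–O bond and tautomerisation to the phenol (known furan/alkyne benzannulation to para-methoxyphenols), the symmetrical dienophile removing any regiochemical question and the furan substitution pattern placing OMe next to the side chain and OH para to it.

Step 9
Reactants: 15 1,1'-{3-hydroxy-6-methoxy-5-[(1R)-1-(TBSO)-4-methylpent-3-en-1-yl]-1,2-phenylene}di(ethan-1-one)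
Product: 16 1,1'-{3-(TBSO)-6-methoxy-5-[(1R)-1-(TBSO)-4-methylpent-3-en-1-yl]-1,2-phenylene}di(ethan-1-one)
Conditions: TBSCl, imidazole, DMAP (catalytic), DMF, 40 °C
Reagents that add atoms: tert-butyldimethylsilyl chloride CC(C)(C)[Si](C)(C)Cl
Why: Silylation of the hydrogen-bonded phenol gives an aryl silyl ether that blocks oxidation of the para-methoxyphenol in step 11 and later falls together with the side-chain TBS group.

Step 10
Reactants: 16 1,1'-{3-(TBSO)-6-methoxy-5-[(1R)-1-(TBSO)-4-methylpent-3-en-1-yl]-1,2-phenylene}di(ethan-1-one)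
Product: 17 arene-1,2-diyl bis(enol silane): the 1,2-bis[1-(trimethylsilyloxy)ethenyl] analogue of 16 (each acetyl group converted into C(OTMS)=CH2)
Conditions: TMSOTf (2.5 equiv), Et3N (4 equiv), CH2Cl2, 0 °C; pentane trituration, filtration under Ar, used crude
Reagents that add atoms: trimethylsilyl trifluoromethanesulfonate C[Si](C)(C)OS(=O)(=O)C(F)(F)F
Why: Soft enolisation of both aryl methyl ketones with TMSOTf and Et3N gives the only possible enol silanes, excess amine deprotonating each silyloxocarbenium ion faster than the neighbouring enol silane can attack it in a Mukaiyama aldol sense.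

Step 11
Reactants: 17 arene-1,2-diyl bis(trimethylsilyl enol ether)
Product: 20 5-(TBSO)-8-methoxy-7-[(1R)-1-(TBSO)-4-methylpent-3-en-1-yl]naphthalene-1,4-dione, via 2,3-dihydroquinone diketone 18 (not isolated), via naphthalene-1,4-diol 19 (not isolated)
Conditions: Ag2O (3 equiv), DMSO, 4 Å molecular sieves, 65 °C, 0.01 M
Reagents that add atoms: none
Why: Proposed new method: Ag2O should cleave the two trimethylsilyl enol ethers to monovalent silver enolates, which shed zerovalent silver to give α-keto radicals; union of the two CH2 termini (radical recombination, or addition of one radical to the neighbouring enol ether followed by a second one-electron oxidation) forms the C2–C3 bond of diketone 18, whose aromatic enol tautomer 19 is then dehydrogenated by a second equivalent of Ag2O to quinone 20. The closest known reaction type is the silver-oxide-mediated oxidative homocoupling of aryl methyl ketone silyl enol ethers to 1,4-diketones, together with intramolecular oxidative couplings of bis(silyl enol ethers) to cyclic 1,4-diketones by one-electron oxidants and the routine Ag2O oxidation of hydroquinones; the ring closure on an arene-1,2-diyl bis(enol ether) and its run-on to the quinone are the untested part. The one ring formed is the six-membered quinone ring, closed between two sp2 CH2 termini in a 6-endo-trig sense if it runs by radical addition (attack at the unsubstituted terminus gives a benzylic α-siloxy radical), which is preferred over 5-exo attack at the substituted carbon. No stereocentre is created, and the side-chain stereocentre is remote from all reacting atoms. The step needs intramolecular C–C coupling ahead of intermolecular coupling, of aldol closure to an indanone and of oxidation of the electron-rich ring: high dilution, the ortho relation of the two enol ethers (the flanking OMe and OTBS groups twist both siloxyvinyl groups out of the ring plane and stack their CH2 termini), the fact that neither carbonyl group is free before the C–C bond exists, and the silyl cap on the para-methoxyphenol should secure this.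

Step 12
Reactants: 20 5-(TBSO)-8-methoxy-7-[(1R)-1-(TBSO)-4-methylpent-3-en-1-yl]naphthalene-1,4-dione
Product: 21 5-hydroxy-7-[(1R)-1-hydroxy-4-methylpent-3-en-1-yl]-8-methoxynaphthalene-1,4-dione
Conditions: HF·pyridine, pyridine, THF, 0 °C to rt
Reagents that add atoms: none
Why: Buffered fluoride cleaves both silyl ethers, the peri aryl ether fastest, without acid strong enough to cyclise the carbinol onto the trisubstituted alkene or to ionise the stereocentre.

Step 13
Reactants: 21 5-hydroxy-7-[(1R)-1-hydroxy-4-methylpent-3-en-1-yl]-8-methoxynaphthalene-1,4-dione; 22 3-methylbut-2-enoic acid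
Product: 23 (1R)-1-(4-hydroxy-1-methoxy-5,8-dioxo-5,8-dihydronaphthalen-2-yl)-4-methylpent-3-en-1-yl 3-methylbut-2-enoate (target)
Conditions: DCC, DMAP (catalytic), CH2Cl2, 0 °C to rt
Reagents that add atoms: none
Why: Steglich esterification forms only the acyl–oxygen bond, so the stereocentre is retained, and the peri hydroxyl, hydrogen-bonded to the C4 carbonyl, is too poor a nucleophile to compete, as in acylations of related hydroxynaphthoquinone carbinols.

## Compound list

1 | methyl 4,5-dibromofuran-2-carboxylate | COC(=O)c1cc(Br)c(Br)o1 | starting material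
2 | methyl 4-bromo-5-methoxyfuran-2-carboxylate (not isolated) | COC(=O)c1cc(Br)c(OC)o1 | intermediate
3 | 4-bromo-5-methoxyfuran-2-carboxylic acid | OC(=O)c1cc(Br)c(OC)o1 | intermediate
4 | 3-bromo-2-methoxyfuran | COc1occc1Br | intermediate
5 | 4-methylpent-3-enoic acid | CC(C)=CCC(=O)O | starting material
6 | N,O-dimethylhydroxylamine hydrochloride | CNOC.Cl | starting material
7 | N-methoxy-N,4-dimethylpent-3-enamide | CC(C)=CCC(=O)N(C)OC | intermediate
8 | 3-lithio-2-methoxyfuran (not isolated) | COc1occc1[Li] | intermediate
9 | 1-(2-methoxyfuran-3-yl)-4-methylpent-3-en-1-one | COc1occc1C(=O)CC=C(C)C | intermediate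
10 | (1R)-1-(2-methoxyfuran-3-yl)-4-methylpent-3-en-1-ol | COc1occc1[C@H](O)CC=C(C)C | intermediate
11 | tert-butyl{[(1R)-1-(2-methoxyfuran-3-yl)-4-methylpent-3-en-1-yl]oxy}dimethylsilane | COc1occc1[C@@H](CC=C(C)C)O[Si](C)(C)C(C)(C)C | intermediate
12 | hex-3-yne-2,5-diol (mixture of stereoisomers) | CC(O)C#CC(C)O | starting material
13 | hex-3-yne-2,5-dione | CC(=O)C#CC(C)=O | intermediate
14 | 1,1'-{1-methoxy-6-[(1R)-1-(TBSO)-4-methylpent-3-en-1-yl]-7-oxabicyclo[2.2.1]hepta-2,5-diene-2,3-diyl}di(ethan-1-one), bridgehead diastereomers (not isolated) | COC12OC(C=C1[C@@H](CC=C(C)C)O[Si](C)(C)C(C)(C)C)C(C(C)=O)=C2C(C)=O | intermediate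
15 | 1,1'-{3-hydroxy-6-methoxy-5-[(1R)-1-(TBSO)-4-methylpent-3-en-1-yl]-1,2-phenylene}di(ethan-1-one) | COc1c([C@@H](CC=C(C)C)O[Si](C)(C)C(C)(C)C)cc(O)c(C(C)=O)c1C(C)=O | intermediate
16 | 1,1'-{3-(TBSO)-6-methoxy-5-[(1R)-1-(TBSO)-4-methylpent-3-en-1-yl]-1,2-phenylene}di(ethan-1-one) | COc1c([C@@H](CC=C(C)C)O[Si](C)(C)C(C)(C)C)cc(O[Si](C)(C)C(C)(C)C)c(C(C)=O)c1C(C)=O | intermediate
17 | bis(TMS enol ether) of 16: 1,2-bis[1-(trimethylsilyloxy)ethenyl]-3-(TBSO)-6-methoxy-5-[(1R)-1-(TBSO)-4-methylpent-3-en-1-yl]benzene | COc1c([C@@H](CC=C(C)C)O[Si](C)(C)C(C)(C)C)cc(O[Si](C)(C)C(C)(C)C)c(C(=C)O[Si](C)(C)C)c1C(=C)O[Si](C)(C)C | intermediate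
18 | 5-(TBSO)-8-methoxy-7-[(1R)-1-(TBSO)-4-methylpent-3-en-1-yl]-2,3-dihydronaphthalene-1,4-dione (not isolated) | COc1c([C@@H](CC=C(C)C)O[Si](C)(C)C(C)(C)C)cc(O[Si](C)(C)C(C)(C)C)c2c1C(=O)CCC2=O | intermediate
19 | 5-(TBSO)-8-methoxy-7-[(1R)-1-(TBSO)-4-methylpent-3-en-1-yl]naphthalene-1,4-diol (not isolated) | COc1c([C@@H](CC=C(C)C)O[Si](C)(C)C(C)(C)C)cc(O[Si](C)(C)C(C)(C)C)c2c(O)ccc(O)c12 | intermediate
20 | 5-(TBSO)-8-methoxy-7-[(1R)-1-(TBSO)-4-methylpent-3-en-1-yl]naphthalene-1,4-dione | COc1c([C@@H](CC=C(C)C)O[Si](C)(C)C(C)(C)C)cc(O[Si](C)(C)C(C)(C)C)c2c1C(=O)C=CC2=O | intermediate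
21 | 5-hydroxy-7-[(1R)-1-hydroxy-4-methylpent-3-en-1-yl]-8-methoxynaphthalene-1,4-dione | COc1c([C@H](O)CC=C(C)C)cc(O)c2c1C(=O)C=CC2=O | intermediate
22 | 3-methylbut-2-enoic acid | CC(C)=CC(=O)O | starting material
23 | (1R)-1-(4-hydroxy-1-methoxy-5,8-dioxo-5,8-dihydronaphthalen-2-yl)-4-methylpent-3-en-1-yl 3-methylbut-2-enoate | COc1c([C@@H](CC=C(C)C)OC(=O)C=C(C)C)cc(O)c2c1C(=O)C=CC2=O | target

## Step count and risks

Total step count: 13. Longest linear sequence: 11 steps (1, 2, 4, 5, 6, 8, 9, 10, 11, 12, 13).

**Step 11 (proposed new method).** The enol ethers may simply be desilylated back to the methyl ketones, couple between molecules, or the electron-rich ring may be oxidised in their place. The fallback uses known chemistry and makes the same C2=C3 bond by olefin metathesis. It sets out from compound 11, before step 8, and so also covers a failure of steps 8 to 10. Compound 11 and dimethyl but-2-ynedioate (CH2Cl2, 0 °C to rt) should give, by the same furan/alkyne benzannulation, dimethyl 3-hydroxy-6-methoxy-5-[(1R)-1-(TBSO)-4-methylpent-3-en-1-yl]benzene-1,2-dicarboxylate F1. Silylation of the phenol (TBSCl, imidazole, DMF) gives the aryl silyl ether diester F2. Reduction with i-Bu2AlH (CH2Cl2, −78 to 0 °C) gives the benzene-1,2-dimethanol F3, and Swern oxidation gives the benzene-1,2-dicarbaldehyde F4. Addition of CH2=CHMgBr (THF, −78 °C) gives the bis(allylic alcohol) F5 as a diastereomer mixture. Ring-closing metathesis with the second-generation Grubbs catalyst RuCl2(=CHPh)(H2IMes)(PCy3) (CH2Cl2, 40 °C) gives the 1,4-dihydronaphthalene-1,4-diol F6. Dess–Martin periodinane (NaHCO3, CH2Cl2) oxidises both carbinols, and the route is rejoined at compound 20.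

**Step 5.** Facial selectivity may be poor, because the 2-methoxy group can compete for the boron Lewis acid and the ketone is a deactivated, vinylogous-ester-like carbonyl; the very electron-rich furyl carbinol may also ionise during work-up. The fallback sets the stereocentre by reagent-controlled C–C bond formation and sets out from compound 4. Bromine–lithium exchange (n-BuLi, THF, −78 °C) and formylation with DMF give 2-methoxyfuran-3-carbaldehyde F7. Brown allylation with the enantiomer of B-allyldiisopinocampheylborane that adds allyl to the Re face of aromatic aldehydes (expected to be the (+)-reagent made from (−)-α-pinene; Et2O, −78 °C, ethanolamine work-up) should give (1R)-1-(2-methoxyfuran-3-yl)but-3-en-1-ol F8. Silylation (TBSCl, imidazole, DMF) gives tert-butyl{[(1R)-1-(2-methoxyfuran-3-yl)but-3-en-1-yl]oxy}dimethylsilane F9. Cross-metathesis with 2-methyl-2-butene as solvent (second-generation Grubbs catalyst RuCl2(=CHPh)(H2IMes)(PCy3), 40 °C) converts the allyl into the prenyl group, and the route is rejoined at compound 11.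

**Step 13.** Chemoselectivity between the secondary alcohol and the phenol may be lost, giving mixtures of mono- and diacylated material. The fallback replaces selective acylation by exhaustive acylation and selective cleavage, and sets out from compound 21. An excess of acid 22 with DCC and stoichiometric DMAP (CH2Cl2, rt) should give (1R)-1-{1-methoxy-4-[(3-methylbut-2-enoyl)oxy]-5,8-dioxo-5,8-dihydronaphthalen-2-yl}-4-methylpent-3-en-1-yl 3-methylbut-2-enoate F10. Brief methanolysis (catalytic K2CO3, MeOH, 0 °C) should remove only the far more labile peri aryl ester, and the route is rejoined at compound 23.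

Further compounds
F1 | step 11 | dimethyl 3-hydroxy-6-methoxy-5-[(1R)-1-(TBSO)-4-methylpent-3-en-1-yl]benzene-1,2-dicarboxylate | COC(=O)c1c(O)cc([C@@H](CC=C(C)C)O[Si](C)(C)C(C)(C)C)c(OC)c1C(=O)OC
F2 | step 11 | dimethyl 3-(TBSO)-6-methoxy-5-[(1R)-1-(TBSO)-4-methylpent-3-en-1-yl]benzene-1,2-dicarboxylate | COC(=O)c1c(O[Si](C)(C)C(C)(C)C)cc([C@@H](CC=C(C)C)O[Si](C)(C)C(C)(C)C)c(OC)c1C(=O)OC
F3 | step 11 | {3-(TBSO)-6-methoxy-5-[(1R)-1-(TBSO)-4-methylpent-3-en-1-yl]-1,2-phenylene}dimethanol | OCc1c(O[Si](C)(C)C(C)(C)C)cc([C@@H](CC=C(C)C)O[Si](C)(C)C(C)(C)C)c(OC)c1CO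
F4 | step 11 | 3-(TBSO)-6-methoxy-5-[(1R)-1-(TBSO)-4-methylpent-3-en-1-yl]benzene-1,2-dicarbaldehyde | O=Cc1c(O[Si](C)(C)C(C)(C)C)cc([C@@H](CC=C(C)C)O[Si](C)(C)C(C)(C)C)c(OC)c1C=O
F5 | step 11 | 1,1'-{3-(TBSO)-6-methoxy-5-[(1R)-1-(TBSO)-4-methylpent-3-en-1-yl]-1,2-phenylene}di(prop-2-en-1-ol), diastereomer mixture at the new carbinol carbons | C=CC(O)c1c(O[Si](C)(C)C(C)(C)C)cc([C@@H](CC=C(C)C)O[Si](C)(C)C(C)(C)C)c(OC)c1C(O)C=C
F6 | step 11 | 5-(TBSO)-8-methoxy-7-[(1R)-1-(TBSO)-4-methylpent-3-en-1-yl]-1,4-dihydronaphthalene-1,4-diol, diastereomer mixture at C1 and C4 | COc1c([C@@H](CC=C(C)C)O[Si](C)(C)C(C)(C)C)cc(O[Si](C)(C)C(C)(C)C)c2c1C(O)C=CC2O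
F7 | step 5 | 2-methoxyfuran-3-carbaldehyde | COc1occc1C=O
F8 | step 5 | (1R)-1-(2-methoxyfuran-3-yl)but-3-en-1-ol | COc1occc1[C@H](O)CC=C
F9 | step 5 | tert-butyl{[(1R)-1-(2-methoxyfuran-3-yl)but-3-en-1-yl]oxy}dimethylsilane | COc1occc1[C@@H](CC=C)O[Si](C)(C)C(C)(C)C
F10 | step 13 | (1R)-1-{1-methoxy-4-[(3-methylbut-2-enoyl)oxy]-5,8-dioxo-5,8-dihydronaphthalen-2-yl}-4-methylpent-3-en-1-yl 3-methylbut-2-enoate | COc1c([C@@H](CC=C(C)C)OC(=O)C=C(C)C)cc(OC(=O)C=C(C)C)c2c1C(=O)C=CC2=O
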